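The route rests on disconnecting C2–C3 and C2''–C3''. In both pyranone rings the aryl-bearing carbon (C2, C2'') stands in a 1,3-relationship to the ketone carbon (C4, C4'') and is bonded to the ring oxygen (O1, O1''); each can therefore start life as the carbonyl of an aryl ester on that oxygen, next to an acetyl group on ring A or ring A''. A single base treatment transfers both aroyl groups from oxygen to the acetyl carbons and delivers a bis(1,3-diketone). The precursor is a C3'–C8'' biaryl bis(aryl ester) whose phenols, except the O7'' methyl ether, are benzylated, so cyclodehydration, twofold asymmetric hydrogenation, reoxidation and one hydrogenolysis finish the synthesis.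

Key step: step 9

Numbering: flavonoid numbering. Unprimed locants and ring A belong to the 5,7-dihydroxyflavanone unit, whose 2-aryl ring is ring B (C1'–C6'). Doubly primed locants and ring A'' belong to the 5-hydroxy-7-methoxyflavanone unit, whose 2-aryl ring is C1'''–C6'''.

Assumption 1: the C3'–C8'' axis (three ortho oxygen substituents, one ortho hydrogen) is taken to rotate freely at room temperature, in line with the target carrying no axial descriptor, so no axial stereochemistry is controlled.

Assumption 2: the sense of induction of the chiral carbene is fixed beforehand on a simple flavone; the (R,R)-ligand is written, and its antipode is used if the model reduction gives the 2R series.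

Assumption 3: compounds 1, 4, 7 and 10 are catalogue chemicals.

Step 1
Reactants: 1 2',6'-dihydroxy-4'-methoxyacetophenone
Product: 2 1-[2-(benzyloxy)-6-hydroxy-4-methoxyphenyl]ethanone
Conditions: BnBr (1.05 equiv), K2CO3 (1.1 equiv), acetone, reflux
Reagents that add atoms: benzyl bromide, BrCc1ccccc1
Why: Williamson etherification should stop after one benzylation, because the remaining hydroxyl is locked in a hydrogen bond to the acetyl carbonyl and is much less nucleophilic.

Step 2
Reactants: 2 1-[2-(benzyloxy)-6-hydroxy-4-methoxyphenyl]ethanone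
Product: 3 1-[6-(benzyloxy)-2-hydroxy-3-iodo-4-methoxyphenyl]ethanone
Conditions: NIS (1.05 equiv), CF3CO2H (cat.), MeCN, 0 °C to rt
Reagents that add atoms: N-iodosuccinimide, O=C1CCC(=O)N1I
Why: Electrophilic aromatic iodination of the phloroglucinol-type ring should take the CH ortho to the free hydroxyl, the less hindered of the two activated sites (the other lies between the benzyloxy and methoxy groups), and one equivalent of reagent limits double iodination.

Step 3
Reactants: 4 4-(benzyloxy)-3-bromobenzaldehyde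
Product: 5 4-(benzyloxy)-3-(4,4,5,5-tetramethyl-1,3,2-dioxaborolan-2-yl)benzaldehyde
Conditions: B2pin2 (1.2 equiv), Pd(dppf)Cl2 (3 mol %), KOAc (3 equiv), 1,4-dioxane, 90 °C
Reagents that add atoms: bis(pinacolato)diboron, CC1(C)OB(OC1(C)C)B1OC(C)(C)C(C)(C)O1
Why: Miyaura borylation of an aryl bromide under acetate conditions tolerates the aldehyde and the benzyl ether.

Step 4
Reactants: 3 1-[6-(benzyloxy)-2-hydroxy-3-iodo-4-methoxyphenyl]ethanone; 5 4-(benzyloxy)-3-(4,4,5,5-tetramethyl-1,3,2-dioxaborolan-2-yl)benzaldehyde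
Product: 6 3-[3-acetyl-4-(benzyloxy)-2-hydroxy-6-methoxyphenyl]-4-(benzyloxy)benzaldehyde
Conditions: Pd(OAc)2 (5 mol %), SPhos (10 mol %), K3PO4 (3 equiv), toluene/H2O 10:1, 90 °C
Reagents that add atoms: none
Why: Suzuki–Miyaura coupling with a dialkylbiarylphosphine ligand suits an aryl iodide flanked by two ortho substituents and forms the C3'–C8'' bond; under phosphate the substrate is a phenoxide whose acetyl group is not enolised, so no aldol reaction with the aldehyde is expected.

Step 5
Reactants: 6 3-[3-acetyl-4-(benzyloxy)-2-hydroxy-6-methoxyphenyl]-4-(benzyloxy)benzaldehyde; 7 4-(benzyloxy)benzoyl chloride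
Product: 8 2-acetyl-3-(benzyloxy)-6-[2-(benzyloxy)-5-formylphenyl]-5-methoxyphenyl 4-(benzyloxy)benzoate
Conditions: Et3N (2 equiv), DMAP (0.2 equiv), CH2Cl2, 0 °C to rt
Reagents that add atoms: none
Why: DMAP-catalysed O-acylation of the only hydroxyl group places the future C2'' carbon and its aryl ring on O1''.

Step 6
Reactants: 8 2-acetyl-3-(benzyloxy)-6-[2-(benzyloxy)-5-formylphenyl]-5-methoxyphenyl 4-(benzyloxy)benzoate
Product: 9 3-[3-acetyl-4-(benzyloxy)-2-{[4-(benzyloxy)benzoyl]oxy}-6-methoxyphenyl]-4-(benzyloxy)benzoic acid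
Conditions: NaClO2, NaH2PO4, 2-methyl-2-butene (large excess), t-BuOH/THF/H2O, rt
Reagents that add atoms: sodium chlorite, [Na+].[O-]Cl=O
Why: Pinnick oxidation turns the aldehyde into the acid near pH 4 without touching the aryl ester, the ketone or the benzyl ethers, and the alkene scavenger removes HOCl before it can chlorinate the electron-rich ring A''.

Step 7
Reactants: 10 2',4',6'-trihydroxyacetophenone
Product: 11 1-[2,4-bis(benzyloxy)-6-hydroxyphenyl]ethanone
Conditions: BnBr (2.1 equiv), K2CO3 (2.2 equiv), DMF, rt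
Reagents that add atoms: benzyl bromide, BrCc1ccccc1
Why: Williamson etherification should take the two hydroxyls that are not chelated and leave the one hydrogen-bonded to the acetyl group free.

Step 8
Reactants: 9 3-[3-acetyl-4-(benzyloxy)-2-{[4-(benzyloxy)benzoyl]oxy}-6-methoxyphenyl]-4-(benzyloxy)benzoic acid; 11 1-[2,4-bis(benzyloxy)-6-hydroxyphenyl]ethanone
Product: 12 2-acetyl-3,5-bis(benzyloxy)phenyl 3-[3-acetyl-4-(benzyloxy)-2-{[4-(benzyloxy)benzoyl]oxy}-6-methoxyphenyl]-4-(benzyloxy)benzoate (the bis-ester)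
Conditions: EDC·HCl (1.5 equiv), DMAP (0.3 equiv), CH2Cl2, rt
Reagents that add atoms: none
Why: Steglich esterification activates only the free carboxylic acid and joins it to the phenol of 11, placing the future C2 carbon on O1, while the electron-rich aryl benzoate already present should not exchange under these mild conditions.

Step 9
Reactants: 12 the bis-ester
Product: 13 1-[2,4-bis(benzyloxy)-6-hydroxyphenyl]-3-{4-(benzyloxy)-3-[4-(benzyloxy)-3-{3-[4-(benzyloxy)phenyl]-3-oxopropanoyl}-2-hydroxy-6-methoxyphenyl]phenyl}propane-1,3-dione (the bis(1,3-diketone), drawn as the diketo tautomer)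
Conditions: LiN(SiMe3)2 (6 equiv), THF (0.02 M), −78 °C to 0 °C, then aq. HCl
Reagents that add atoms: none
Why: LiN(SiMe3)2 turns each acetyl group into its lithium enolate, whose carbon adds to the carbonyl of the aryl ester on the neighbouring oxygen through a six-membered cyclic tetrahedral intermediate (6-exo-trig addition) that collapses with the phenoxide as leaving group, so each aroyl group ends on carbon and C2–C3 and C2''–C3'' are formed. This is the Baker–Venkataraman rearrangement, an intramolecular Claisen-type acyl transfer that is well established for single 2-acyloxyacetophenones, including 2,4,6-trioxygenated ones, and is run here on two such units in one molecule. No ring remains in the product, because the cyclic intermediate reopens, and no stereocentre is created. The selectivity needed is that each enolate takes only the aroyl group on its own ring; the ortho arrangement secures this, because the six-membered transition state is much faster than any intermolecular or large-ring Claisen condensation, and dilution suppresses the latter further. Excess base is used because each migration ends in a phenoxide and a diketone enolate, and these anionic products should resist further acylation or retro-Claisen cleavage until the acidic quench. The hindered O1'' beside the biaryl axis only has to release an acyl group it already carries, so the crowded surroundings of C8'' take no part in carbon–carbon bond formation.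

Step 10
Reactants: 13 the bis(1,3-diketone)
Product: 14 5,7-bis(benzyloxy)-2-{4-(benzyloxy)-3-[5-(benzyloxy)-2-[4-(benzyloxy)phenyl]-7-methoxy-4-oxo-4H-chromen-8-yl]phenyl}-4H-chromen-4-one (the biflavone)
Conditions: TsOH·H2O (20 mol %), toluene, 90 °C
Reagents that add atoms: none
Why: Acid-catalysed cyclodehydration closes both 4H-pyran-4-one rings by addition of each free phenol to the distal aryl ketone and loss of water; each diketone has only one free phenol, so only one regiochemistry is possible, and the mild acid should spare the peri benzyl ethers.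

Step 11
Reactants: 14 the biflavone
Product: 15 (2S,4S)-5,7-bis(benzyloxy)-2-{4-(benzyloxy)-3-[(2S,4S)-5-(benzyloxy)-2-[4-(benzyloxy)phenyl]-4-hydroxy-7-methoxychroman-8-yl]phenyl}chroman-4-ol (the bis(cis-flavan-4-ol))
Conditions: Ru(cod)(2-methylallyl)2 (10 mol %), (R,R)-1,3-bis[1-(naphthalen-1-yl)ethyl]-4,5-dihydroimidazolium tetrafluoroborate (SINpEt·HBF4, 20 mol %), KOtBu (30 mol %), n-hexane, 70 °C, then 14 in toluene, H2 (100 bar), 25–40 °C
Reagents that add atoms: none
Why: Asymmetric hydrogenation of the flavone C2=C3 bond with ruthenium–NHC catalysts is established, and the chiral carbene should select one face of each pyranone independently of the remote other unit, setting C2 and C2'' as S under catalyst control; the ketones are then reduced to the 2,4-cis alcohols, whose C4 and C4'' configuration is erased in step 12, any unreduced ketone converges there, and two independent events push most stereochemical errors into separable diastereomers.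

Step 12
Reactants: 15 the bis(cis-flavan-4-ol)
Product: 16 (2S)-5,7-bis(benzyloxy)-2-{4-(benzyloxy)-3-[(2S)-5-(benzyloxy)-2-[4-(benzyloxy)phenyl]-7-methoxy-4-oxochroman-8-yl]phenyl}chroman-4-one (the pentabenzyl bis-flavanone)
Conditions: Dess–Martin periodinane (3 equiv), pyridine (6 equiv), CH2Cl2, 0 °C to rt
Reagents that add atoms: none
Why: Dess–Martin oxidation of the two benzylic secondary alcohols restores the C4 and C4'' ketones under buffered, non-enolising conditions, so the untouched C2 and C2'' centres keep their S configuration.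

Step 13
Reactants: 16 the pentabenzyl bis-flavanone
Product: 17 (2S)-5,7-dihydroxy-2-{4-hydroxy-3-[(2S)-5-hydroxy-2-(4-hydroxyphenyl)-7-methoxy-4-oxochroman-8-yl]phenyl}chroman-4-one (the target)
Conditions: H2 (1 atm), 10% Pd/C, THF/MeOH, rt
Reagents that add atoms: none
Why: Hydrogenolysis over palladium should cleave the five aryl benzyl ethers under neutral conditions and leave the O7'' methyl ether, avoiding the acid or base that could open the flavanone rings and scramble C2 and C2''.

Compound list
1 | 2',6'-dihydroxy-4'-methoxyacetophenone | CC(=O)c1c(O)cc(OC)cc1O | starting material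
2 | 1-[2-(benzyloxy)-6-hydroxy-4-methoxyphenyl]ethanone | CC(=O)c1c(O)cc(OC)cc1OCc1ccccc1 | intermediate
3 | 1-[6-(benzyloxy)-2-hydroxy-3-iodo-4-methoxyphenyl]ethanone | CC(=O)c1c(O)c(I)c(OC)cc1OCc1ccccc1 | intermediate
4 | 4-(benzyloxy)-3-bromobenzaldehyde | O=Cc1ccc(OCc2ccccc2)c(Br)c1 | starting material
5 | 4-(benzyloxy)-3-(4,4,5,5-tetramethyl-1,3,2-dioxaborolan-2-yl)benzaldehyde | O=Cc1ccc(OCc2ccccc2)c(B2OC(C)(C)C(C)(C)O2)c1 | intermediate
6 | 3-[3-acetyl-4-(benzyloxy)-2-hydroxy-6-methoxyphenyl]-4-(benzyloxy)benzaldehyde | CC(=O)c1c(O)c(-c2cc(C=O)ccc2OCc2ccccc2)c(OC)cc1OCc1ccccc1 | intermediate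
7 | 4-(benzyloxy)benzoyl chloride | O=C(Cl)c1ccc(OCc2ccccc2)cc1 | starting material
8 | 2-acetyl-3-(benzyloxy)-6-[2-(benzyloxy)-5-formylphenyl]-5-methoxyphenyl 4-(benzyloxy)benzoate | CC(=O)c1c(OC(=O)c2ccc(OCc3ccccc3)cc2)c(-c2cc(C=O)ccc2OCc2ccccc2)c(OC)cc1OCc1ccccc1 | intermediate
9 | 3-[3-acetyl-4-(benzyloxy)-2-{[4-(benzyloxy)benzoyl]oxy}-6-methoxyphenyl]-4-(benzyloxy)benzoic acid | CC(=O)c1c(OC(=O)c2ccc(OCc3ccccc3)cc2)c(-c2cc(C(=O)O)ccc2OCc2ccccc2)c(OC)cc1OCc1ccccc1 | intermediate
10 | 2',4',6'-trihydroxyacetophenone | CC(=O)c1c(O)cc(O)cc1O | starting material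
11 | 1-[2,4-bis(benzyloxy)-6-hydroxyphenyl]ethanone | CC(=O)c1c(O)cc(OCc2ccccc2)cc1OCc1ccccc1 | intermediate
12 | 2-acetyl-3,5-bis(benzyloxy)phenyl 3-[3-acetyl-4-(benzyloxy)-2-{[4-(benzyloxy)benzoyl]oxy}-6-methoxyphenyl]-4-(benzyloxy)benzoate (bis-ester, precursor of the key step) | COc1cc(OCc2ccccc2)c(C(C)=O)c(OC(=O)c2ccc(OCc3ccccc3)cc2)c1-c1cc(C(=O)Oc2cc(OCc3ccccc3)cc(OCc3ccccc3)c2C(C)=O)ccc1OCc1ccccc1 | intermediate
13 | 1-[2,4-bis(benzyloxy)-6-hydroxyphenyl]-3-{4-(benzyloxy)-3-[4-(benzyloxy)-3-{3-[4-(benzyloxy)phenyl]-3-oxopropanoyl}-2-hydroxy-6-methoxyphenyl]phenyl}propane-1,3-dione (bis(1,3-diketone), product of the key step) | COc1cc(OCc2ccccc2)c(C(=O)CC(=O)c2ccc(OCc3ccccc3)cc2)c(O)c1-c1cc(C(=O)CC(=O)c2c(O)cc(OCc3ccccc3)cc2OCc2ccccc2)ccc1OCc1ccccc1 | intermediate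
14 | 5,7-bis(benzyloxy)-2-{4-(benzyloxy)-3-[5-(benzyloxy)-2-[4-(benzyloxy)phenyl]-7-methoxy-4-oxo-4H-chromen-8-yl]phenyl}-4H-chromen-4-one | COc1cc(OCc3ccccc3)c2c(c1-c1cc(-c3cc(=O)c4c(OCc5ccccc5)cc(OCc5ccccc5)cc4o3)ccc1OCc1ccccc1)oc(-c1ccc(OCc3ccccc3)cc1)cc2=O | intermediate
15 | (2S,4S)-5,7-bis(benzyloxy)-2-{4-(benzyloxy)-3-[(2S,4S)-5-(benzyloxy)-2-[4-(benzyloxy)phenyl]-4-hydroxy-7-methoxychroman-8-yl]phenyl}chroman-4-ol | COc1cc(OCc3ccccc3)c2c(c1-c1cc([C@@H]3C[C@H](O)c4c(OCc5ccccc5)cc(OCc5ccccc5)cc4O3)ccc1OCc1ccccc1)O[C@H](c1ccc(OCc3ccccc3)cc1)C[C@@H]2O | intermediate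
16 | (2S)-5,7-bis(benzyloxy)-2-{4-(benzyloxy)-3-[(2S)-5-(benzyloxy)-2-[4-(benzyloxy)phenyl]-7-methoxy-4-oxochroman-8-yl]phenyl}chroman-4-one | COc1cc(OCc3ccccc3)c2c(c1-c1cc([C@@H]3CC(=O)c4c(OCc5ccccc5)cc(OCc5ccccc5)cc4O3)ccc1OCc1ccccc1)O[C@H](c1ccc(OCc3ccccc3)cc1)CC2=O | intermediate
17 | (2S)-5,7-dihydroxy-2-{4-hydroxy-3-[(2S)-5-hydroxy-2-(4-hydroxyphenyl)-7-methoxy-4-oxochroman-8-yl]phenyl}chroman-4-one (CNP0237714.1) | COc1cc(O)c2c(c1-c1cc([C@@H]3CC(=O)c4c(O)cc(O)cc4O3)ccc1O)O[C@H](c1ccc(O)cc1)CC2=O | target

Total step count: 13 steps.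
Longest linear sequence: 11 steps (steps 1, 2, 4, 5, 6, 8, 9, 10, 11, 12, 13). Steps 3 and 7 prepare the two side fragments.

Steps most likely to fail

1. Step 11. Facial discrimination at one or both C2=C3 bonds may be poor, since the biaryl beside C2 and the 8-aryl group beside O1'' crowd the catalyst. The second pyranone may also react sluggishly once the first is reduced, leaving a mixture of C2/C2'' stereoisomers. The fallback replaces catalyst control by resolution. It sets out from 14: hydrogenation under the same ruthenium conditions, but with the achiral carbene from 1,3-dicyclohexylimidazolium chloride, should give the bis(flavan-4-ol) stereoisomer mixture F1. Oxidation as in step 12 should then give the bis-flavanone as its four C2/C2'' stereoisomers F2. The (2S,2''S) isomer is separated from F2 by preparative HPLC on a polysaccharide chiral stationary phase (the two diastereomeric pairs may already part on silica), and the route is rejoined at 16.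

2. Step 9. The second acyl shift may stall after the first, or a liberated phenoxide may attack the other aryl ester, so that acyl exchange and ester cleavage erode the twofold process. The fallback builds the two heterocycles one after the other, so that only one ester is present in each rearrangement. It sets out from 9: LiN(SiMe3)2 (4 equiv, one taken by the acid) in THF should give the diketone acid F3. TsOH in toluene should close F3 to the flavone acid F4. Steglich esterification of F4 with 11 should give the flavone ester F5. A second Baker–Venkataraman shift on F5 should give the flavone diketone F6. Cyclodehydration of F6 as in step 10 rejoins the route at 14.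

3. Step 4. Transmetalation to the doubly ortho-substituted arylpalladium phenoxide may be slow, so that protodeboronation of 5 and hydrodeiodination of 3 take over. The fallback replaces the base-mediated boron coupling by a tin coupling. It sets out from 4: Bu3SnSnBu3 with Pd(PPh3)4 in toluene at 110 °C should give 4-(benzyloxy)-3-(tributylstannyl)benzaldehyde F7. Copper-assisted Stille coupling of F7 with 3 (Pd(PPh3)4, CuI, CsF, DMF, 50 °C) rejoins the route at 6.

Further compounds
F1 | step 11 | 5,7-bis(benzyloxy)-2-{4-(benzyloxy)-3-[5-(benzyloxy)-2-[4-(benzyloxy)phenyl]-4-hydroxy-7-methoxychroman-8-yl]phenyl}chroman-4-ol, mixture of stereoisomers | COc1cc(OCc3ccccc3)c2c(c1-c1cc(C3CC(O)c4c(OCc5ccccc5)cc(OCc5ccccc5)cc4O3)ccc1OCc1ccccc1)OC(c1ccc(OCc3ccccc3)cc1)CC2O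
F2 | step 11 | 5,7-bis(benzyloxy)-2-{4-(benzyloxy)-3-[5-(benzyloxy)-2-[4-(benzyloxy)phenyl]-7-methoxy-4-oxochroman-8-yl]phenyl}chroman-4-one, mixture of the four C2/C2'' stereoisomers | COc1cc(OCc3ccccc3)c2c(c1-c1cc(C3CC(=O)c4c(OCc5ccccc5)cc(OCc5ccccc5)cc4O3)ccc1OCc1ccccc1)OC(c1ccc(OCc3ccccc3)cc1)CC2=O
F3 | step 9 | 4-(benzyloxy)-3-[4-(benzyloxy)-3-{3-[4-(benzyloxy)phenyl]-3-oxopropanoyl}-2-hydroxy-6-methoxyphenyl]benzoic acid | COc1cc(OCc2ccccc2)c(C(=O)CC(=O)c2ccc(OCc3ccccc3)cc2)c(O)c1-c1cc(C(=O)O)ccc1OCc1ccccc1
F4 | step 9 | 4-(benzyloxy)-3-{5-(benzyloxy)-2-[4-(benzyloxy)phenyl]-7-methoxy-4-oxo-4H-chromen-8-yl}benzoic acid | COc1cc(OCc3ccccc3)c2c(c1-c1cc(C(=O)O)ccc1OCc1ccccc1)oc(-c1ccc(OCc3ccccc3)cc1)cc2=O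
F5 | step 9 | 2-acetyl-3,5-bis(benzyloxy)phenyl 4-(benzyloxy)-3-{5-(benzyloxy)-2-[4-(benzyloxy)phenyl]-7-methoxy-4-oxo-4H-chromen-8-yl}benzoate | COc1cc(OCc3ccccc3)c2c(c1-c1cc(C(=O)Oc3cc(OCc4ccccc4)cc(OCc4ccccc4)c3C(C)=O)ccc1OCc1ccccc1)oc(-c1ccc(OCc3ccccc3)cc1)cc2=O
F6 | step 9 | 1-[2,4-bis(benzyloxy)-6-hydroxyphenyl]-3-[4-(benzyloxy)-3-{5-(benzyloxy)-2-[4-(benzyloxy)phenyl]-7-methoxy-4-oxo-4H-chromen-8-yl}phenyl]propane-1,3-dione | COc1cc(OCc3ccccc3)c2c(c1-c1cc(C(=O)CC(=O)c3c(O)cc(OCc4ccccc4)cc3OCc3ccccc3)ccc1OCc1ccccc1)oc(-c1ccc(OCc3ccccc3)cc1)cc2=O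
F7 | step 4 | 4-(benzyloxy)-3-(tributylstannyl)benzaldehyde | O=Cc1ccc(OCc2ccccc2)c([Sn](CCCC)(CCCC)CCCC)c1
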